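**Plan**

1. Retrosynthesis: the quinone methide is unmasked from a triaryl carbinol, which is cut at the bond between the methide carbon and one 4-oxygenated aryl ring (aryllithium + diaryl ketone); the CH2OH is traced back to a methyl ester.
2. Ring A, the central benzene, carries four contiguous carbon substituents (C1 methide carbon, C2 aryl, C6 arylethynyl, C5 CH2OH) next to two adjacent CH (C3, C4). Cutting C2–C3 and C4–C5 makes C5–C6–C1–C2 the diene of a 3-carbomethoxy-2-pyrone and C3/C4 ethyl vinyl ether.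
3. The pyrone is cut at its C4–C5 bond and its lactone C–O bond into a symmetric bis-aryl 1,3-diketone and an alkynylidene malonate (arylpropynal + dimethyl malonate).
4. Forward: diketone and ynal are made, joined by Michael addition/lactonisation and dehydrogenated to the pyrone (first ring). The cycloaddition with loss of CO2 and ethanol then builds ring A, the only carbocycle that has to be made. Reduction, silylation, re-oxidation and aryllithium addition give the triaryl carbinol.
5. All four phenols travel as benzyl ethers, so that one BCl3 treatment at −78 °C followed by dilute acid releases the phenols, the CH2OH and the quinone methide.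
6. Stereochemistry: the target has no stereocentre; every sp3 centre made on the way (dihydropyranone, cycloadduct, carbinols) forms as a mixture and is erased again.

Key step: step 6

Assumption: the target SMILES has no stereodescriptor and selaginellin has no stereocentre (rotation about the ring A aryl bonds is taken as free), so the constitution alone defines the compound; the two 4-oxygenated rings on the methide carbon are interchangeable by tautomerism, so either may end as the quinone.

**Route**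

Step 1
Reactants: 1 4'-(benzyloxy)acetophenone; 2 methyl 4-(benzyloxy)benzoate
Product: 3 1,3-bis[4-(benzyloxy)phenyl]propane-1,3-dione
Conditions: NaH (2.5 equiv), THF, reflux (slow addition of 1); then aq. HCl
Reagents that add atoms: none
Why: Crossed Claisen condensation in which the sodium enolate of the methyl ketone acylates on the non-enolisable benzoate, the equilibrium being pulled over by deprotonation of the 1,3-diketone formed.

Step 2
Reactants: 4 1-(benzyloxy)-4-ethynylbenzene
Product: 6 3-[4-(benzyloxy)phenyl]prop-2-ynal, via lithium acetylide 5 (not isolated)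
Conditions: n-BuLi, THF, −78 °C; DMF, −78 → 0 °C; reverse quench into aq. KH2PO4/MTBE
Reagents that add atoms: N,N-dimethylformamide, CN(C)C=O
Why: Formylation of a lithium acetylide with DMF, the lithium hemiaminal alkoxide persisting until the buffered reverse quench, which should release the ynal without letting dimethylamine add back to the triple bond.

Step 3
Reactants: 6 3-[4-(benzyloxy)phenyl]prop-2-ynal; 7 dimethyl malonate
Product: 8 dimethyl 2-{3-[4-(benzyloxy)phenyl]prop-2-yn-1-ylidene}propanedioate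
Conditions: TiCl4, pyridine, THF, 0 °C → rt
Reagents that add atoms: none
Why: Knoevenagel condensation under TiCl4/pyridine, which forces the weakly acidic malonate onto the aldehyde and avoids secondary-amine catalysts that would add to the ynal; the two esters are identical, so no alkene geometry arises.

Step 4
Reactants: 3 1,3-bis[4-(benzyloxy)phenyl]propane-1,3-dione; 8 dimethyl 2-{3-[4-(benzyloxy)phenyl]prop-2-yn-1-ylidene}propanedioate
Product: 10 methyl 5-[4-(benzyloxy)benzoyl]-6-[4-(benzyloxy)phenyl]-4-{[4-(benzyloxy)phenyl]ethynyl}-2-oxo-3,4-dihydro-2H-pyran-3-carboxylate, via Michael adduct 9 (not isolated)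
Conditions: DBU (0.1 equiv), toluene, rt; then p-TsOH·H2O (0.3 equiv), reflux through 4 Å sieves (MeOH removed)
Reagents that add atoms: none
Why: Michael addition of the 1,3-diketone enolate to the doubly activated alkene (1,4-attack at the propargylic carbon, the usual site for soft carbon nucleophiles on alkynylidene malonates) followed by acid-catalysed enol-lactonisation driven by removal of methanol; the two new sp3 centres form as a racemic diastereomer mixture and are erased in step 5.

Step 5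
Reactants: 10 methyl 5-[4-(benzyloxy)benzoyl]-6-[4-(benzyloxy)phenyl]-4-{[4-(benzyloxy)phenyl]ethynyl}-2-oxo-3,4-dihydro-2H-pyran-3-carboxylate
Product: 11 methyl 5-[4-(benzyloxy)benzoyl]-6-[4-(benzyloxy)phenyl]-4-{[4-(benzyloxy)phenyl]ethynyl}-2-oxo-2H-pyran-3-carboxylate
Conditions: DDQ (1.3 equiv), 1,4-dioxane, 90 °C
Reagents that add atoms: none
Why: DDQ dehydrogenation in which hydride is taken from the propargylic, allylic C4–H of the ester enol and the acidic C3 proton is lost, giving the conjugated 2-pyrone as in the usual conversion of 3-acyl-3,4-dihydropyranones and dihydrocoumarins into the unsaturated lactones.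

Step 6
Reactants: 11 methyl 5-[4-(benzyloxy)benzoyl]-6-[4-(benzyloxy)phenyl]-4-{[4-(benzyloxy)phenyl]ethynyl}-2-oxo-2H-pyran-3-carboxylate; 12 ethyl vinyl ether
Product: 15 methyl 3-[4-(benzyloxy)benzoyl]-4-[4-(benzyloxy)phenyl]-2-{[4-(benzyloxy)phenyl]ethynyl}benzoate, via bridged lactone 13 (not isolated), via ethoxycyclohexadiene 14 (not isolated)
Conditions: ethyl vinyl ether (10 equiv), toluene, sealed tube, 130 °C; then DBU (0.2 equiv), rt
Reagents that add atoms: none
Why: The 3-ester and 5-aroyl groups lower the LUMO of the pyrone diene (C3=C4–C5=C6), which should take up the electron-rich enol ether in a concerted but asynchronous inverse-electron-demand Diels–Alder reaction, the CH2 terminus bonding to pyrone C6 and the ethoxy-bearing carbon to C3. The bridged lactone then loses CO2 by retro-[4+2] at the reaction temperature and the resulting 6-ethoxycyclohexa-1,3-diene loses ethanol by E1cB elimination (its ring CH2 is vinylogously acidic through the aroyl and ester groups), which DBU completes. The closest known reaction type is the cycloaddition of 2-pyrone-3-carboxylates with vinyl ethers or ketene acetals that ends in benzoates after extrusion of CO2 and alcohol. Ring A is the one ring closed, by an intermolecular [4+2] cycloaddition that makes both new σ-bonds (ring A C2–C3 and C4–C5) in the same step. No stereocentre has to be controlled, because the bridgehead and ethoxy-bearing centres of 13 and 14, formed as isomer mixtures, are all flattened on aromatisation and both dienophile carbons end as CH, which also makes the orientation of the enol ether irrelevant. The selectivity needed is chemoselectivity for the diene over the diarylalkyne and the ketone, secured by the electron-poor diene/electron-rich dienophile pairing and by the absence of acid or metal catalysts that could activate the alkyne.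

Step 7
Reactants: 15 methyl 3-[4-(benzyloxy)benzoyl]-4-[4-(benzyloxy)phenyl]-2-{[4-(benzyloxy)phenyl]ethynyl}benzoate
Product: 16 [4-(benzyloxy)phenyl]{6-[4-(benzyloxy)phenyl]-2-{[4-(benzyloxy)phenyl]ethynyl}-3-(hydroxymethyl)phenyl}methanol
Conditions: DIBAL-H (5 equiv), CH2Cl2, −78 → 0 °C; Rochelle salt
Reagents that add atoms: none
Why: Hydride reduction with DIBAL-H takes the methyl ester to the primary alcohol and the diaryl ketone to the carbinol at low temperature, where hydroalumination of the diarylalkyne should not compete; the carbinol centre is racemic and is re-oxidised in step 9.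

Step 8
Reactants: 16 [4-(benzyloxy)phenyl]{6-[4-(benzyloxy)phenyl]-2-{[4-(benzyloxy)phenyl]ethynyl}-3-(hydroxymethyl)phenyl}methanol
Product: 17 [4-(benzyloxy)phenyl]{6-[4-(benzyloxy)phenyl]-2-{[4-(benzyloxy)phenyl]ethynyl}-3-({[tert-butyl(dimethyl)silyl]oxy}methyl)phenyl}methanol
Conditions: TBSCl (1.1 equiv), imidazole, CH2Cl2, 0 °C
Reagents that add atoms: tert-butyldimethylsilyl chloride, CC(C)(C)[Si](C)(C)Cl
Why: Selective silylation of a primary alcohol, since the secondary diarylcarbinol is flanked by two ortho substituents of ring A and should react far more slowly with TBSCl/imidazole than the unhindered benzylic CH2OH.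

Step 9
Reactants: 17 [4-(benzyloxy)phenyl]{6-[4-(benzyloxy)phenyl]-2-{[4-(benzyloxy)phenyl]ethynyl}-3-({[tert-butyl(dimethyl)silyl]oxy}methyl)phenyl}methanol
Product: 18 [4-(benzyloxy)phenyl]{6-[4-(benzyloxy)phenyl]-2-{[4-(benzyloxy)phenyl]ethynyl}-3-({[tert-butyl(dimethyl)silyl]oxy}methyl)phenyl}methanone
Conditions: Dess–Martin periodinane, CH2Cl2, rt
Reagents that add atoms: none
Why: Dess–Martin oxidation of a secondary benzhydrol to the diaryl ketone under near-neutral conditions that should leave the silyl ether, the benzyl ethers and the alkyne untouched.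

Step 10
Reactants: 18 [4-(benzyloxy)phenyl]{6-[4-(benzyloxy)phenyl]-2-{[4-(benzyloxy)phenyl]ethynyl}-3-({[tert-butyl(dimethyl)silyl]oxy}methyl)phenyl}methanone; 19 1-(benzyloxy)-4-bromobenzene
Product: 21 bis[4-(benzyloxy)phenyl]{6-[4-(benzyloxy)phenyl]-2-{[4-(benzyloxy)phenyl]ethynyl}-3-({[tert-butyl(dimethyl)silyl]oxy}methyl)phenyl}methanol, via 4-(benzyloxy)phenyllithium 20 (not isolated)
Conditions: 19, n-BuLi, THF, −78 °C; then 18, −78 → −20 °C; aq. NH4Cl
Reagents that add atoms: none
Why: Bromine–lithium exchange followed by 1,2-addition of the aryllithium to a non-enolisable diaryl ketone, which is the only electrophile left now that the former ester is a silyl ether; the two aryl groups on the new carbinol carbon are identical, so no stereocentre is created.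

Step 11
Reactants: 21 bis[4-(benzyloxy)phenyl]{6-[4-(benzyloxy)phenyl]-2-{[4-(benzyloxy)phenyl]ethynyl}-3-({[tert-butyl(dimethyl)silyl]oxy}methyl)phenyl}methanol
Product: 23 selaginellin, via selaginellin silyl ether 22 (not isolated)
Conditions: BCl3 (1 M in CH2Cl2, excess), C6HMe5, CH2Cl2, −78 °C; then 1 M aq. HCl–THF, 0 °C → rt
Reagents that add atoms: none
Why: Debenzylation of aryl benzyl ethers with BCl3 and pentamethylbenzene as a non-basic benzyl-cation scavenger at −78 °C also ionises the tertiary carbinol to the triarylmethyl cation, and aqueous acid then cleaves the primary silyl ether while the 4-hydroxy-substituted cation loses a proton to give the quinone methide (dehydration of a 4-hydroxytrityl carbinol to a fuchsone).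

**Compound list**

1 | 4'-(benzyloxy)acetophenone | CC(=O)c1ccc(OCc2ccccc2)cc1 | starting material
2 | methyl 4-(benzyloxy)benzoate | COC(=O)c1ccc(OCc2ccccc2)cc1 | starting material
3 | 1,3-bis[4-(benzyloxy)phenyl]propane-1,3-dione | O=C(CC(=O)c1ccc(OCc2ccccc2)cc1)c1ccc(OCc2ccccc2)cc1 | intermediate
4 | 1-(benzyloxy)-4-ethynylbenzene | C#Cc1ccc(OCc2ccccc2)cc1 | starting material
5 | lithium [4-(benzyloxy)phenyl]acetylide (formed in the flask) | [Li]C#Cc1ccc(OCc2ccccc2)cc1 | intermediate
6 | 3-[4-(benzyloxy)phenyl]prop-2-ynal | O=CC#Cc1ccc(OCc2ccccc2)cc1 | intermediate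
7 | dimethyl malonate | COC(=O)CC(=O)OC | starting material
8 | dimethyl 2-{3-[4-(benzyloxy)phenyl]prop-2-yn-1-ylidene}propanedioate | COC(=O)C(=CC#Cc1ccc(OCc2ccccc2)cc1)C(=O)OC | intermediate
9 | dimethyl 2-{2-[4-(benzyloxy)benzoyl]-3-[4-(benzyloxy)phenyl]-1-{[4-(benzyloxy)phenyl]ethynyl}-3-oxopropyl}propanedioate (racemic, formed in the flask) | COC(=O)C(C(=O)OC)C(C#Cc1ccc(OCc2ccccc2)cc1)C(C(=O)c1ccc(OCc2ccccc2)cc1)C(=O)c1ccc(OCc2ccccc2)cc1 | intermediate
10 | methyl 5-[4-(benzyloxy)benzoyl]-6-[4-(benzyloxy)phenyl]-4-{[4-(benzyloxy)phenyl]ethynyl}-2-oxo-3,4-dihydro-2H-pyran-3-carboxylate (racemic, cis/trans mixture) | COC(=O)C1C(C#Cc2ccc(OCc3ccccc3)cc2)C(C(=O)c2ccc(OCc3ccccc3)cc2)=C(c2ccc(OCc3ccccc3)cc2)OC1=O | intermediate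
11 | methyl 5-[4-(benzyloxy)benzoyl]-6-[4-(benzyloxy)phenyl]-4-{[4-(benzyloxy)phenyl]ethynyl}-2-oxo-2H-pyran-3-carboxylate | COC(=O)C1=C(C#Cc2ccc(OCc3ccccc3)cc2)C(C(=O)c2ccc(OCc3ccccc3)cc2)=C(c2ccc(OCc3ccccc3)cc2)OC1=O | intermediate
12 | ethyl vinyl ether | C=COCC | starting material
13 | methyl 6-[4-(benzyloxy)benzoyl]-1-[4-(benzyloxy)phenyl]-5-{[4-(benzyloxy)phenyl]ethynyl}-8-ethoxy-3-oxo-2-oxabicyclo[2.2.2]oct-5-ene-4-carboxylate (racemic, endo/exo mixture, formed in the flask) | COC(=O)C12C(=O)OC(c3ccc(OCc4ccccc4)cc3)(CC1OCC)C(C(=O)c1ccc(OCc3ccccc3)cc1)=C2C#Cc1ccc(OCc2ccccc2)cc1 | intermediate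
14 | methyl 3-[4-(benzyloxy)benzoyl]-4-[4-(benzyloxy)phenyl]-2-{[4-(benzyloxy)phenyl]ethynyl}-6-ethoxycyclohexa-1,3-diene-1-carboxylate (racemic, formed in the flask) | COC(=O)C1=C(C#Cc2ccc(OCc3ccccc3)cc2)C(C(=O)c2ccc(OCc3ccccc3)cc2)=C(c2ccc(OCc3ccccc3)cc2)CC1OCC | intermediate
15 | methyl 3-[4-(benzyloxy)benzoyl]-4-[4-(benzyloxy)phenyl]-2-{[4-(benzyloxy)phenyl]ethynyl}benzoate | COC(=O)c1ccc(-c2ccc(OCc3ccccc3)cc2)c(C(=O)c2ccc(OCc3ccccc3)cc2)c1C#Cc1ccc(OCc2ccccc2)cc1 | intermediate
16 | [4-(benzyloxy)phenyl]{6-[4-(benzyloxy)phenyl]-2-{[4-(benzyloxy)phenyl]ethynyl}-3-(hydroxymethyl)phenyl}methanol (racemic) | OCc1ccc(-c2ccc(OCc3ccccc3)cc2)c(C(O)c2ccc(OCc3ccccc3)cc2)c1C#Cc1ccc(OCc2ccccc2)cc1 | intermediate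
17 | [4-(benzyloxy)phenyl]{6-[4-(benzyloxy)phenyl]-2-{[4-(benzyloxy)phenyl]ethynyl}-3-({[tert-butyl(dimethyl)silyl]oxy}methyl)phenyl}methanol (racemic) | CC(C)(C)[Si](C)(C)OCc1ccc(-c2ccc(OCc3ccccc3)cc2)c(C(O)c2ccc(OCc3ccccc3)cc2)c1C#Cc1ccc(OCc2ccccc2)cc1 | intermediate
18 | [4-(benzyloxy)phenyl]{6-[4-(benzyloxy)phenyl]-2-{[4-(benzyloxy)phenyl]ethynyl}-3-({[tert-butyl(dimethyl)silyl]oxy}methyl)phenyl}methanone | CC(C)(C)[Si](C)(C)OCc1ccc(-c2ccc(OCc3ccccc3)cc2)c(C(=O)c2ccc(OCc3ccccc3)cc2)c1C#Cc1ccc(OCc2ccccc2)cc1 | intermediate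
19 | 1-(benzyloxy)-4-bromobenzene | Brc1ccc(OCc2ccccc2)cc1 | starting material
20 | 4-(benzyloxy)phenyllithium (formed in the flask) | [Li]c1ccc(OCc2ccccc2)cc1 | intermediate
21 | bis[4-(benzyloxy)phenyl]{6-[4-(benzyloxy)phenyl]-2-{[4-(benzyloxy)phenyl]ethynyl}-3-({[tert-butyl(dimethyl)silyl]oxy}methyl)phenyl}methanol | CC(C)(C)[Si](C)(C)OCc1ccc(-c2ccc(OCc3ccccc3)cc2)c(C(O)(c2ccc(OCc3ccccc3)cc2)c2ccc(OCc3ccccc3)cc2)c1C#Cc1ccc(OCc2ccccc2)cc1 | intermediate
22 | 4-[{3-({[tert-butyl(dimethyl)silyl]oxy}methyl)-6-(4-hydroxyphenyl)-2-[(4-hydroxyphenyl)ethynyl]phenyl}(4-hydroxyphenyl)methylidene]cyclohexa-2,5-dien-1-one (selaginellin silyl ether, formed in the flask) | CC(C)(C)[Si](C)(C)OCc1ccc(-c2ccc(O)cc2)c(C(c2ccc(O)cc2)=C2C=CC(=O)C=C2)c1C#Cc1ccc(O)cc1 | intermediate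
23 | selaginellin, 4-[{3-(hydroxymethyl)-6-(4-hydroxyphenyl)-2-[(4-hydroxyphenyl)ethynyl]phenyl}(4-hydroxyphenyl)methylidene]cyclohexa-2,5-dien-1-one | O=C1C=CC(=C(c2ccc(O)cc2)c2c(-c3ccc(O)cc3)ccc(CO)c2C#Cc2ccc(O)cc2)C=C1 | target

**Step count and risks**

Total steps: 11. Longest linear sequence: 10 steps (steps 2–11, from 4); step 1 is a one-step side branch that joins at step 4.

Steps most likely to fail:

Step 4. The conjugate addition may revert on heating, and ring closure may stall at the open-chain adduct because loss of methanol to an enol lactone is uphill unless the alcohol is removed. The enol oxygen may also add to the alkyne instead of the ester. The fallback sets out from 6 (with 3) and comes back at 10, closing the lactone from an activated acid and not from a methyl ester. Knoevenagel condensation of 6 with commercial tert-butyl methyl malonate (TiCl4, pyridine, THF) should give 1-tert-butyl 3-methyl 2-{3-[4-(benzyloxy)phenyl]prop-2-yn-1-ylidene}propanedioate F1. DBU-catalysed Michael addition of 3 at rt should give the mixed-ester adduct 1-tert-butyl 3-methyl 2-{2-[4-(benzyloxy)benzoyl]-3-[4-(benzyloxy)phenyl]-1-{[4-(benzyloxy)phenyl]ethynyl}-3-oxopropyl}propanedioate F2. TFA–CH2Cl2 at 0 °C should remove the tert-butyl group to give the half-acid 2-{2-[4-(benzyloxy)benzoyl]-3-[4-(benzyloxy)phenyl]-1-{[4-(benzyloxy)phenyl]ethynyl}-3-oxopropyl}-3-methoxy-3-oxopropanoic acid F3. Carbodiimide activation (EDC·HCl, CH2Cl2, rt) should then acylate the diketone enol oxygen irreversibly and give 10.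

Step 5. Hydride abstraction from the electron-poor C4–H may be slow, and prolonged heating with DDQ may start to oxidise the benzylic CH2 groups of the ethers. The fallback sets out from 10 and comes back at 11 by an ionic selenoxide route. Deprotonation at C3 (NaH, THF, −78 °C) and trapping with PhSeCl, expected anti to the C4 alkynyl group, should give methyl 5-[4-(benzyloxy)benzoyl]-6-[4-(benzyloxy)phenyl]-4-{[4-(benzyloxy)phenyl]ethynyl}-2-oxo-3-(phenylselanyl)-3,4-dihydro-2H-pyran-3-carboxylate F4. Oxidation with H2O2 (CH2Cl2, 0 °C) should give the selenoxide methyl 3-(benzeneseleninyl)-5-[4-(benzyloxy)benzoyl]-6-[4-(benzyloxy)phenyl]-4-{[4-(benzyloxy)phenyl]ethynyl}-2-oxo-3,4-dihydro-2H-pyran-3-carboxylate F5. Its selenium is syn to H-4, so syn-elimination at or below rt should deliver 11.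

Step 11. Ionisation of the carbinol gives a long-lived triarylmethyl cation beside the alkyne and the silyloxymethyl group. Loss of benzyl from the two cation-stabilising rings may be slow, and Lewis-acid-induced closure of a neighbouring oxygen onto the alkyne may compete. The fallback sets out from 18 and comes back at 23; it exchanges the phenol protecting groups before the carbinol exists, so the last unmasking is a fluoride desilylation.

- BCl3/C6HMe5 (CH2Cl2, −78 °C) on ketone 18, where no carbocation can form and the primary silyl ether is expected to stay, should give the triphenol (4-hydroxyphenyl){3-({[tert-butyl(dimethyl)silyl]oxy}methyl)-6-(4-hydroxyphenyl)-2-[(4-hydroxyphenyl)ethynyl]phenyl}methanone F6.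
- TBSCl/imidazole (DMF, rt) should give the tetrasilyl ether (4-{[tert-butyl(dimethyl)silyl]oxy}phenyl){3-({[tert-butyl(dimethyl)silyl]oxy}methyl)-6-(4-{[tert-butyl(dimethyl)silyl]oxy}phenyl)-2-[(4-{[tert-butyl(dimethyl)silyl]oxy}phenyl)ethynyl]phenyl}methanone F7.
- Addition of 4-{[tert-butyl(dimethyl)silyl]oxy}phenyllithium F8, made from commercial (4-bromophenoxy)(tert-butyl)dimethylsilane and n-BuLi in THF at −78 °C, should give the carbinol bis(4-{[tert-butyl(dimethyl)silyl]oxy}phenyl){3-({[tert-butyl(dimethyl)silyl]oxy}methyl)-6-(4-{[tert-butyl(dimethyl)silyl]oxy}phenyl)-2-[(4-{[tert-butyl(dimethyl)silyl]oxy}phenyl)ethynyl]phenyl}methanol F9.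
- TBAF buffered with AcOH (THF, 0 °C) followed by a dilute-acid wash should remove the five silyl groups and dehydrate to 23.

Further compounds
F1 | step 4 | 1-tert-butyl 3-methyl 2-{3-[4-(benzyloxy)phenyl]prop-2-yn-1-ylidene}propanedioate (E/Z mixture) | COC(=O)C(=CC#Cc1ccc(OCc2ccccc2)cc1)C(=O)OC(C)(C)C
F2 | step 4 | 1-tert-butyl 3-methyl 2-{2-[4-(benzyloxy)benzoyl]-3-[4-(benzyloxy)phenyl]-1-{[4-(benzyloxy)phenyl]ethynyl}-3-oxopropyl}propanedioate (diastereomer mixture) | COC(=O)C(C(=O)OC(C)(C)C)C(C#Cc1ccc(OCc2ccccc2)cc1)C(C(=O)c1ccc(OCc2ccccc2)cc1)C(=O)c1ccc(OCc2ccccc2)cc1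
F3 | step 4 | 2-{2-[4-(benzyloxy)benzoyl]-3-[4-(benzyloxy)phenyl]-1-{[4-(benzyloxy)phenyl]ethynyl}-3-oxopropyl}-3-methoxy-3-oxopropanoic acid (diastereomer mixture) | COC(=O)C(C(=O)O)C(C#Cc1ccc(OCc2ccccc2)cc1)C(C(=O)c1ccc(OCc2ccccc2)cc1)C(=O)c1ccc(OCc2ccccc2)cc1
F4 | step 5 | methyl 5-[4-(benzyloxy)benzoyl]-6-[4-(benzyloxy)phenyl]-4-{[4-(benzyloxy)phenyl]ethynyl}-2-oxo-3-(phenylselanyl)-3,4-dihydro-2H-pyran-3-carboxylate (racemic) | COC(=O)C1([Se]c2ccccc2)C(C#Cc2ccc(OCc3ccccc3)cc2)C(C(=O)c2ccc(OCc3ccccc3)cc2)=C(c2ccc(OCc3ccccc3)cc2)OC1=O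
F5 | step 5 | methyl 3-(benzeneseleninyl)-5-[4-(benzyloxy)benzoyl]-6-[4-(benzyloxy)phenyl]-4-{[4-(benzyloxy)phenyl]ethynyl}-2-oxo-3,4-dihydro-2H-pyran-3-carboxylate (racemic) | COC(=O)C1([Se](=O)c2ccccc2)C(C#Cc2ccc(OCc3ccccc3)cc2)C(C(=O)c2ccc(OCc3ccccc3)cc2)=C(c2ccc(OCc3ccccc3)cc2)OC1=O
F6 | step 11 | (4-hydroxyphenyl){3-({[tert-butyl(dimethyl)silyl]oxy}methyl)-6-(4-hydroxyphenyl)-2-[(4-hydroxyphenyl)ethynyl]phenyl}methanone | CC(C)(C)[Si](C)(C)OCc1ccc(-c2ccc(O)cc2)c(C(=O)c2ccc(O)cc2)c1C#Cc1ccc(O)cc1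
F7 | step 11 | (4-{[tert-butyl(dimethyl)silyl]oxy}phenyl){3-({[tert-butyl(dimethyl)silyl]oxy}methyl)-6-(4-{[tert-butyl(dimethyl)silyl]oxy}phenyl)-2-[(4-{[tert-butyl(dimethyl)silyl]oxy}phenyl)ethynyl]phenyl}methanone | CC(C)(C)[Si](C)(C)OCc1ccc(-c2ccc(O[Si](C)(C)C(C)(C)C)cc2)c(C(=O)c2ccc(O[Si](C)(C)C(C)(C)C)cc2)c1C#Cc1ccc(O[Si](C)(C)C(C)(C)C)cc1
F8 | step 11 | 4-{[tert-butyl(dimethyl)silyl]oxy}phenyllithium | [Li]c1ccc(O[Si](C)(C)C(C)(C)C)cc1
F9 | step 11 | bis(4-{[tert-butyl(dimethyl)silyl]oxy}phenyl){3-({[tert-butyl(dimethyl)silyl]oxy}methyl)-6-(4-{[tert-butyl(dimethyl)silyl]oxy}phenyl)-2-[(4-{[tert-butyl(dimethyl)silyl]oxy}phenyl)ethynyl]phenyl}methanol | CC(C)(C)[Si](C)(C)OCc1ccc(-c2ccc(O[Si](C)(C)C(C)(C)C)cc2)c(C(O)(c2ccc(O[Si](C)(C)C(C)(C)C)cc2)c2ccc(O[Si](C)(C)C(C)(C)C)cc2)c1C#Cc1ccc(O[Si](C)(C)C(C)(C)C)cc1
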